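Rings C and D are disconnected together. Ring C (C8, C9, C11–C14) shares C8–C14 with cyclopentane ring D (C7, C8, C14, C4', C10') and carries H at C11 and oxygen at C12, so it maps onto a ring-B-fused furan (C8, C9, C11, C12, O) plus a C13≡C14 isopropyl alkyne held on spiro carbon C4'. One intramolecular furan–alkyne Diels–Alder reaction with bridge opening forms C8–C14 and C12–C13, closes both rings and delivers the C12 phenol. Its precursor is the silylated aldol of a cis-fused furano-decalone (polyene cyclisation, C5 epimerisation) and a sabinene-derived α-alkynyl aldehyde; phenol ortho-oxidation, tautomerisation and desilylation finish.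

Key step: step 13

Numbering: abietane numbering for the diterpene part, α/β as in the usual abietane drawing (C20 methyl β); primed numbers for the thujane (C1' isopropyl-bearing, C4' spiro, C5' bridgehead CH, C6' cyclopropane CH2, C10' carbinol carbon).
Remark (assumption): the target SMILES has H-5 and C20 on the same face (A/B cis, 5β-H, 10β-CH3); the cis-fused 6-ketone is assumed to be the thermodynamic C5 epimer, so the trans junction from the cyclisation is equilibrated in step 6.
Remark: a six-membered ring B needs a two-carbon link between furan C2 and the olefin, which the sulfone carbon supplies. C10' comes from formaldehyde because ozonolysis removes the sabinene methylene. C7 in 26–30 is drawn as the aldol should deliver it (side chain β); it is a temporary centre erased in step 14.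

Step 1
Reactants: 1 furfuryl alcohol
Product: 3 2-[(phenylsulfonyl)methyl]furan, via 2-(chloromethyl)furan 2 (not isolated)
Conditions: SOCl2, Et3N, Et2O, −20 °C; filter; PhSO2Na, DMF, 0 °C to rt
Reagents that add atoms: sodium benzenesulfinate, [Na+].[O-]S(=O)c1ccccc1
Why: The labile furfuryl chloride is made cold and used at once, and S-alkylation of the sulfinate by this benzylic-type halide (SN2, classical sulfone synthesis) should give the sulfone; no stereocentre is involved.

Step 2
Reactants: 3 2-[(phenylsulfonyl)methyl]furan; 4 geranyl bromide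
Product: 6 2-[(3E)-4,8-dimethyl-1-(phenylsulfonyl)nona-3,7-dien-1-yl]furan, via lithio sulfone 5 (not isolated)
Conditions: n-BuLi, THF, −78 °C; then 4, −78 to 0 °C
Reagents that add atoms: none
Why: Alkylation of the α-sulfonyl carbanion with the primary allylic bromide (Julia-type sulfone alkylation, SN2 without allylic transposition) joins furan C2 to the E-olefin through the two carbons C7 and C6 that a six-membered ring B needs; the sulfonyl carbon is racemic and is erased in step 4.

Step 3
Reactants: 6 2-[(3E)-4,8-dimethyl-1-(phenylsulfonyl)nona-3,7-dien-1-yl]furan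
Product: 8 trans-fused tricyclic sulfone (5α-H 10β-CH3; both C7 epimers), via monocyclic olefin 7 (not isolated)
Conditions: (R)-2-(2-fluorobenzyloxy)-2'-hydroxy-1,1'-binaphthyl·SnCl4 (chiral LBA, 1.5 equiv), toluene, −78 °C; then CF3CO2H, SnCl4, i-PrNO2, −78 °C
Reagents that add atoms: none
Why: Enantioface-selective protonation of the terminal olefin by the chiral Lewis acid-assisted Brønsted acid starts a chair-folded cation–olefin bicyclisation (biomimetic polyene cyclisation) that sets C5 under reagent control, places H-5 and C20 trans by anti addition across the E-olefin and ends by attack of furan C3 (C9) on the C10 cation, while the achiral acid drives monocyclic olefin 7 on to the same trans product under control of C5; the (R)-ligand is expected to give the 10β-methyl series.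

Step 4
Reactants: 8 trans-fused tricyclic sulfone
Product: 9 trans-fused C6=C7 olefin (vinylfuran)
Conditions: t-BuOK, THF/t-BuOH, 60 °C
Reagents that add atoms: none
Why: Base-induced β-elimination of benzenesulfinate (dehydrosulfonylation) is driven by conjugation of the new C6=C7 bond with the furan and makes both C7 epimers converge; C10 is untouched and any C5 epimerisation is harmless because C5 is equilibrated in step 6.

Step 5
Reactants: 9 trans-fused C6=C7 olefin
Product: 11 trans-fused 6α-alcohol, via 6α-alkylborane 10 (not isolated)
Conditions: BH3·THF, THF, 0 °C; then NaOH, H2O2, 0 °C to rt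
Reagents that add atoms: hydrogen peroxide, OO
Why: Syn hydroboration–oxidation of the furan-conjugated olefin puts boron on C6 (β to the heteroarene, as with styrenes and 6,7-dehydroabietanes) from the α-face away from the axial C20 methyl, and the C6 carbinol configuration is erased in step 6.

Step 6
Reactants: 11 trans-fused 6α-alcohol
Product: 13 cis-fused furano-decalone (5β-H 10β-CH3 6-ketone), via trans-fused ketone 12 (not isolated)
Conditions: Dess–Martin periodinane, NaHCO3, CH2Cl2, rt; then NaOMe (0.2 equiv), MeOH, degassed, 40 °C
Reagents that add atoms: none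
Why: Dess–Martin oxidation gives the trans-fused β-tetralone-type ketone 12 and catalytic methoxide then equilibrates C5 through the C5=C6 enolate to the cis-fused ketone, expected to be favoured because it relieves the eclipsing of the C6 carbonyl with the equatorial C4 methyl and the 1,3-diaxial C4β/C20 methyl contact; C10 is not enolisable, so only C5 changes.

Step 7
Reactants: 14 (+)-sabinene
Product: 16 sabina ketone, via sabinene ozonide 15 (not isolated)
Conditions: O3, CH2Cl2, −78 °C; Me2S, −78 °C to rt
Reagents that add atoms: ozone, [O-][O+]=O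
Why: Criegee ozonolysis of the 1,1-disubstituted exocyclic olefin with reductive work-up gives the cyclopropyl ketone and leaves C1' and C5' untouched.

Step 8
Reactants: 16 sabina ketone; 17 3-methylbut-1-yne
Product: 20 tertiary propargylic methyl carbonate (alkyne anti to C6'), via lithium acetylide 18 (not isolated), via lithium alkoxide 19 (not isolated)
Conditions: n-BuLi, THF, −78 °C; 16, −78 °C; ClCO2Me, −78 °C to rt
Reagents that add atoms: methyl chloroformate, COC(=O)Cl
Why: 1,2-Addition of the lithium acetylide to the ketone from the face anti to the cyclopropane methylene (the usual preference of bicyclo[3.1.0]hexan-2-ones) followed by O-acylation of the alkoxide in the same flask gives the tertiary propargylic carbonate with oxygen syn to C6'; this centre is consumed in step 9.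

Step 9
Reactants: 20 tertiary propargylic methyl carbonate; 21 formaldehyde
Product: 23 homopropargylic alcohol (alkyne syn to C6'), via allenylzinc 22 (not isolated)
Conditions: Pd(PPh3)4 (5 mol %), Et2Zn, THF, −20 °C to rt; CH2O (gas from cracked paraformaldehyde), −78 to 0 °C; aq NH4Cl
Reagents that add atoms: none
Why: Anti SN2' ionisation of the propargylic carbonate by zerovalent palladium and transmetallation with Et2Zn (umpolung to an allenylzinc) are followed by cyclic SE2' addition to formaldehyde at C4', so the C4'–C10' bond forms on the face anti to the cyclopropane methylene, which is both the face carrying zinc and the less hindered one, and the alkyne ends syn to C6' as the spiro centre of the target requires.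

Step 10
Reactants: 23 homopropargylic alcohol
Product: 24 α-alkynyl thujane aldehyde
Conditions: Dess–Martin periodinane, NaHCO3, CH2Cl2, 0 °C to rt
Reagents that add atoms: none
Why: Dess–Martin oxidation of the neopentyl primary alcohol gives a non-enolisable α-quaternary aldehyde, so C4' cannot epimerise.

Step 11
Reactants: 13 cis-fused furano-decalone; 24 α-alkynyl thujane aldehyde
Product: 26 anti-aldol adduct (β-hydroxy ketone), via enol borinate 25 (not isolated)
Conditions: (c-C6H11)2BCl, Et3N, Et2O, −78 to 0 °C; 24, −78 to −20 °C; MeOH, pH 7 buffer, H2O2, 0 °C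
Reagents that add atoms: none
Why: Regioselective enolisation toward the furylic C7 methylene gives the E-enol borinate of the cyclic ketone, whose closed Zimmerman–Traxler transition state (anti-selective boron aldol) with the aldehyde approaching the convex β-face of the cis-fused bicycle fixes C10' in the sense of the target (hydroxyl cis to C5' once ring D is closed), while C7 is a temporary centre and C5 is not enolised under these kinetic conditions.

Step 12
Reactants: 26 anti-aldol adduct
Product: 27 furan-fused decalone carrying the alkynyl thujane (C10' silyl ether)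
Conditions: TBSOTf, 2,6-lutidine, CH2Cl2, −78 to 0 °C
Reagents that add atoms: tert-butyldimethylsilyl triflate, CC(C)(C)[Si](C)(C)OS(=O)(=O)C(F)(F)F
Why: Silylation of the hindered secondary alcohol with the silyl triflate and a non-nucleophilic base (standard protection) blocks retro-aldol cleavage and β-elimination in step 13 without touching a stereocentre.

Step 13
Reactants: 27 furan-fused decalone carrying the alkynyl thujane
Product: 29 hexacyclic C12 phenol silyl ether, via oxanorbornadiene 28 (not isolated)
Conditions: o-dichlorobenzene (degassed), BHT, 180 °C, sealed tube; then CSA (10 mol %), CH2Cl2, rt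
Reagents that add atoms: none
Why: On heating, the electron-rich 2,3-dialkylfuran (diene C8=C9–C11=C12) adds suprafacially across the tethered dialkyl alkyne to give 7-oxanorbornadiene 28, and catalytic acid then ionises the C8–O bond of the bridge (tertiary, doubly allylic cation) so that loss of H-12 aromatises ring C to the C12 phenol. The closest known reaction type is the intramolecular furan–alkyne Diels–Alder reaction with oxa-bridge opening to a phenol. Ring D (C8, C7, C10', C4', C14) closes through the three-atom tether as the five-membered ring of the intramolecular [4+2] mode, and ring C (C8, C9, C11, C12, C13, C14) closes through the two new σ-bonds C8–C14 and C12–C13 of the cycloaddition itself. No stereocentre is created that survives, because C8 and C12 of 28 become aromatic. The step needs regioselectivity and a reactive conformer: the tether allows only C14 to reach C8 and C13 to reach C12, opening at tertiary C8 and not at secondary C12 leaves the oxygen on C12 next to the isopropyl group, and the quaternary spiro carbon C4', the bulky silyloxy group on C10' and the anchoring of C7 in ring B (side chain pseudo-axial on the convex β-face) hold the alkyne over the furan. Aromatisation makes the sequence irreversible, and the silyl ether prevents retro-aldol loss of the side chain at the forcing temperature.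

Step 14
Reactants: 29 hexacyclic C12 phenol silyl ether
Product: 31 silyl-protected quinone methide, via 11,12-ortho-quinone 30 (not isolated)
Conditions: IBX (1.5 equiv), DMF, rt, dark; then Et3N (0.1 equiv), CH2Cl2, 0 °C
Reagents that add atoms: 2-iodoxybenzoic acid, O=C1OI(=O)(O)c2ccccc12
Why: IBX delivers oxygen to the free ortho position C11 of the phenol (regioselective ortho-oxygenation to the 11,12-quinone, since C13 is blocked) and the quinone then tautomerises by loss of the doubly activated H-7 to the extended quinone methide of the 6-oxo series (as in taxodione-type abietanes), which erases C7; the silyl ether shields the C10' carbinol from oxidation.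

Step 15
Reactants: 31 silyl-protected quinone methide
Product: 32 target CNP0178265.2
Conditions: HF·pyridine, THF, 0 °C to rt
Reagents that add atoms: none
Why: Fluoride-mediated cleavage of the silyl ether under buffered acidic conditions (standard desilylation) frees the C10' hydroxyl without enolising C5 or adding to the quinone methide.

Compound list
1 | furfuryl alcohol (furan-2-ylmethanol) | OCc1ccco1 | starting material
2 | 2-(chloromethyl)furan | ClCc1ccco1 | intermediate
3 | 2-[(phenylsulfonyl)methyl]furan | O=S(=O)(Cc1ccco1)c1ccccc1 | intermediate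
4 | geranyl bromide, (2E)-1-bromo-3,7-dimethylocta-2,6-diene | CC(C)=CCC/C(C)=C/CBr | starting material
5 | lithio sulfone, [furan-2-yl(phenylsulfonyl)methyl]lithium | [Li]C(c1ccco1)S(=O)(=O)c1ccccc1 | intermediate
6 | 2-[(3E)-4,8-dimethyl-1-(phenylsulfonyl)nona-3,7-dien-1-yl]furan, racemic at the sulfonyl carbon (C7) | CC(C)=CCC/C(C)=C/CC(c1ccco1)S(=O)(=O)c1ccccc1 | intermediate
7 | monocyclic olefin, 2-[2-(2,6,6-trimethylcyclohex-2-en-1-yl)-1-(phenylsulfonyl)ethyl]furan, C5 configured as in 8 (endocyclic isomer drawn) | O=S(=O)(c1ccccc1)C(c1ccco1)C[C@H]1C(C)(C)CCC=C1C | intermediate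
8 | trans-fused tricyclic sulfone, 4-(phenylsulfonyl)-6,6,9a-trimethyl-4,5,5a,6,7,8,9,9a-octahydronaphtho[2,1-b]furan, 5α-H and 10β-CH3 in abietane terms, both C7 epimers | O=S(=O)(c1ccccc1)C1C[C@H]2C(C)(C)CCC[C@]2(C)c2ccoc21 | intermediate
9 | trans-fused C6=C7 olefin, 6,6,9a-trimethyl-5a,6,7,8,9,9a-hexahydronaphtho[2,1-b]furan (5α-H, 10β-CH3) | C1=C[C@H]2C(C)(C)CCC[C@]2(C)c2ccoc21 | intermediate
10 | 6α-alkylborane of 9 (BH2 on C6, α-face) | C1[C@H]([BH2])[C@H]2C(C)(C)CCC[C@]2(C)c2ccoc21 | intermediate
11 | trans-fused 6α-alcohol, 6,6,9a-trimethyl-4,5,5a,6,7,8,9,9a-octahydronaphtho[2,1-b]furan-5-ol (6α-OH, 5α-H, 10β-CH3) | C1[C@H](O)[C@H]2C(C)(C)CCC[C@]2(C)c2ccoc21 | intermediate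
12 | trans-fused ketone, (5aS,9aS)-6,6,9a-trimethyl-5a,6,7,8,9,9a-hexahydronaphtho[2,1-b]furan-5(4H)-one (5α-H, 10β-CH3) | C1C(=O)[C@H]2C(C)(C)CCC[C@]2(C)c2ccoc21 | intermediate
13 | cis-fused furano-decalone, (5aR,9aS)-6,6,9a-trimethyl-5a,6,7,8,9,9a-hexahydronaphtho[2,1-b]furan-5(4H)-one (5β-H, 10β-CH3, C6 ketone, furan O on C8) | C1C(=O)[C@@H]2C(C)(C)CCC[C@]2(C)c2ccoc21 | intermediate
14 | (+)-sabinene, (1R,5R)-4-methylidene-1-(propan-2-yl)bicyclo[3.1.0]hexane | C=C1CC[C@]2(C(C)C)C[C@@H]21 | starting material
15 | sabinene ozonide (spiro 1,2,4-trioxolane on C4', spiro centre unassigned) | C1OOC3(O1)CC[C@]2(C(C)C)C[C@@H]23 | intermediate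
16 | sabina ketone, (1S,5R)-5-(propan-2-yl)bicyclo[3.1.0]hexan-2-one | O=C1CC[C@]2(C(C)C)C[C@@H]21 | intermediate
17 | 3-methylbut-1-yne | CC(C)C#C | starting material
18 | lithium 3-methylbut-1-yn-1-ide | [Li]C#CC(C)C | intermediate
19 | lithium alkoxide of 2-(3-methylbut-1-yn-1-yl)-5-(propan-2-yl)bicyclo[3.1.0]hexan-2-ol (alkyne anti to the cyclopropane CH2, O syn) | CC(C)C#C[C@@]1(O[Li])CC[C@]2(C(C)C)C[C@@H]21 | intermediate
20 | methyl 2-(3-methylbut-1-yn-1-yl)-5-(propan-2-yl)bicyclo[3.1.0]hexan-2-yl carbonate (alkyne anti to the cyclopropane CH2, O syn) | CC(C)C#C[C@@]1(OC(=O)OC)CC[C@]2(C(C)C)C[C@@H]21 | intermediate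
21 | formaldehyde (monomer from paraformaldehyde) | C=O | starting material
22 | allenylzinc, ethyl{3-methyl-1-[5-(propan-2-yl)bicyclo[3.1.0]hexan-2-ylidene]but-1-en-2-yl}zinc (zinc on C13, axis unassigned) | CC[Zn]C(C(C)C)=C=C1CC[C@]2(C(C)C)C[C@@H]21 | intermediate
23 | [2-(3-methylbut-1-yn-1-yl)-5-(propan-2-yl)bicyclo[3.1.0]hexan-2-yl]methanol (alkyne syn to the cyclopropane CH2, CH2OH anti) | CC(C)C#C[C@]1(CO)CC[C@]2(C(C)C)C[C@@H]21 | intermediate
24 | 2-(3-methylbut-1-yn-1-yl)-5-(propan-2-yl)bicyclo[3.1.0]hexane-2-carbaldehyde (alkyne syn to the cyclopropane CH2, CHO anti) | CC(C)C#C[C@]1(C=O)CC[C@]2(C(C)C)C[C@@H]21 | intermediate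
25 | dicyclohexylboron enolate of 13 (C6–O–B, C6=C7) | C1=C(OB(C3CCCCC3)C3CCCCC3)[C@@H]2C(C)(C)CCC[C@]2(C)c2ccoc21 | intermediate
26 | anti-aldol adduct: 13 carrying on C7 (β-face) the CH(OH) group C10' bonded to C4' of the alkynyl thujane; C10' as in the target | CC(C)C#C[C@@]5(CC[C@]6(C(C)C)C[C@@H]65)[C@H](O)[C@H]3C(=O)[C@@H]4C(C)(C)CCC[C@]4(C)c2ccoc23 | intermediate
27 | furan-fused decalone carrying the alkynyl thujane, C10' tert-butyldimethylsilyl ether of 26 | CC(C)C#C[C@@]5(CC[C@]6(C(C)C)C[C@@H]65)[C@H](O[Si](C)(C)C(C)(C)C)[C@H]3C(=O)[C@@H]4C(C)(C)CCC[C@]4(C)c2ccoc23 | intermediate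
28 | 7-oxanorbornadiene cycloadduct (O bridging C8 and C12, C8–C14 and C12–C13 formed on the β-face, C9=C11 and C13=C14) | CC(C)C1=C2[C@@]5(CC[C@]6(C(C)C)C[C@@H]65)[C@H](O[Si](C)(C)C(C)(C)C)[C@H]3C(=O)[C@@H]4C(C)(C)CCC[C@]4(C)C(=C[C@@H]1O7)[C@@]237 | intermediate
29 | hexacyclic C12 phenol silyl ether (aromatic ring C, 13-isopropyl, 12-OH, C6 ketone, ring D closed, C10' OTBS, 7-H) | CC(C)c1c(O)cc2c3c1[C@@]5(CC[C@]6(C(C)C)C[C@@H]65)[C@H](O[Si](C)(C)C(C)(C)C)[C@H]3C(=O)[C@@H]4C(C)(C)CCC[C@]24C | intermediate
30 | 11,12-ortho-quinone of 29 (C11=O, C12=O, C8=C9, C13=C14, 7-H) | CC(C)C=1C(=O)C(=O)C2=C3C=1[C@@]5(CC[C@]6(C(C)C)C[C@@H]65)[C@H](O[Si](C)(C)C(C)(C)C)[C@H]3C(=O)[C@@H]4C(C)(C)CCC[C@]24C | intermediate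
31 | silyl-protected quinone methide (target with C10' OTBS) | CC(C)C1=C2C3=C(C(=O)[C@@H]4C(C)(C)CCC[C@]4(C)C3=C(O)C1=O)[C@@H](O[Si](C)(C)C(C)(C)C)[C@]21CC[C@]2(C(C)C)C[C@@H]21 | intermediate
32 | CNP0178265.2: 11-hydroxy-6,12-dioxo-abieta-7,9(11),13-triene (A/B cis) spiro-fused through C14–C4' and C7–C10'(OH) to the thujane | CC(C)C1=C2C3=C(C(=O)[C@@H]4C(C)(C)CCC[C@]4(C)C3=C(O)C1=O)[C@@H](O)[C@]21CC[C@]2(C(C)C)C[C@@H]21 | target

Total step count: 15. Longest linear sequence: 11 steps (steps 1–6, then 11–15); the sabinene branch (steps 7–10) joins at step 11.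

Steps most likely to fail

Step 13 (key step). The dialkyl alkyne may be too poor a dienophile, so that retro-cycloaddition or thermal breakdown of the β-silyloxy ketone outruns ring closure. The fallback sets out from 27 and replaces the concerted thermal cycloaddition by π-acid catalysis (PtCl2 or Ph3PAuNTf2, toluene, 60–80 °C; furan–yne phenol synthesis). The metal-activated alkyne is attacked by the furan C8=C9 bond, the furan opens to a carbonyl carbene and recloses through the oxepine to the 12,13-arene oxide F1. This opens at tertiary C13 and aromatises, so the same bonds C8–C14 and C12–C13 are formed and the route is rejoined at phenol 29.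

Step 3. The sulfone may bind the tin Lewis acid or be ionised at the furfuryl carbon, so that protonation loses its enantioface control or the inductively deactivated furan fails to terminate and the material stops at monocyclic olefins. The fallback sets out from 6: reductive desulfonylation (Na(Hg), Na2HPO4, MeOH, −20 °C) gives 2-[(3E)-4,8-dimethylnona-3,7-dien-1-yl]furan F2, the sulfone-free substrate class for which the chiral-acid bicyclisation is established. Cyclisation under the conditions of step 3 gives the trans-fused tricyclic furan F3. Dehydrogenation of the furylic C6–C7 bond with DDQ (1 equiv, benzene, rt) then comes back to the route at olefin 9.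

Step 6. The equilibration at C5 may stop at an unfavourable cis to trans ratio, or be outrun by self-condensation or autoxidation of the β-tetralone-type ketone. The fallback sets the cis junction kinetically and sets out from 3. Alkylation of 5 with neryl bromide (made from nerol) gives the (Z)-sulfone F4. Cyclisation with the chiral acid (ligand enantiomer chosen for the configuration drawn in F5), where anti addition across the Z-olefin should place H-5 and C20 cis with H-5 on the β-face, gives the cis-fused tricyclic sulfone F5. Elimination as in step 4 gives the cis-fused olefin F6 and hydroboration–oxidation as in step 5 gives the cis-fused alcohol F7. Dess–Martin oxidation without the base treatment comes back at ketone 13, which is then kept away from enolising base.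

Further compounds
F1 | step 13 | 12,13-arene oxide of ring C (epoxide across C12–C13, C9=C11 and C8=C14) | CC(C)C12OC1C=C7C3=C2[C@@]5(CC[C@]6(C(C)C)C[C@@H]65)[C@H](O[Si](C)(C)C(C)(C)C)[C@H]3C(=O)[C@@H]4C(C)(C)CCC[C@]74C
F2 | step 3 | 2-[(3E)-4,8-dimethylnona-3,7-dien-1-yl]furan | CC(C)=CCC/C(C)=C/CCc1ccco1
F3 | step 3 | trans-fused tricyclic furan, 6,6,9a-trimethyl-4,5,5a,6,7,8,9,9a-octahydronaphtho[2,1-b]furan (5α-H, 10β-CH3) | C1C[C@H]2C(C)(C)CCC[C@]2(C)c2ccoc21
F4 | step 6 | 2-[(3Z)-4,8-dimethyl-1-(phenylsulfonyl)nona-3,7-dien-1-yl]furan | CC(C)=CCC/C(C)=C\CC(c1ccco1)S(=O)(=O)c1ccccc1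
F5 | step 6 | cis-fused tricyclic sulfone (5β-H, 10β-CH3, both C7 epimers) | O=S(=O)(c1ccccc1)C1C[C@@H]2C(C)(C)CCC[C@]2(C)c2ccoc21
F6 | step 6 | cis-fused C6=C7 olefin (5β-H, 10β-CH3) | C1=C[C@@H]2C(C)(C)CCC[C@]2(C)c2ccoc21
F7 | step 6 | cis-fused 6-alcohol (5β-H, 10β-CH3, C6 unassigned) | C1C(O)[C@@H]2C(C)(C)CCC[C@]2(C)c2ccoc21
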